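**Strategy.** Everything rests on closing ring A onto a preformed ring B by forming the C3–C4 bond (labdane numbering) through an Ireland–Claisen ring contraction. The step exploits that quaternary C4 carries an oxidised carbon (C18, the later CH2OH) and lies 1,4 to C1 within ring A. C18 is tied to a C1 vinyl carbinol as a δ-lactone fused to ring B, so one [3,3] shift closes ring A, builds the C4 quaternary centre and transfers the C1 configuration to it. The precursor is an α-methyl unsaturated bicyclic lactone whose dienolate leaves a C5=C6 alkene, later used to set C5 and C6 by hydroboration. A single catalytically set, finally erased stereocentre (C8) relays all others.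

Key step: step 5

Remark on numbering and configuration: labdane numbering is used throughout. Ring A = C1, C2, C3, C4, C5, C10; ring B = C5 to C10. C4 carries C19 (CH3) and C18 (CH2OH), C10 carries C20 (CH3), C8 carries C17 (CH3), and C9 carries the side chain C11 to C16 with the ester carbon C15. The target SMILES is read as the (1R,4R,4aS,5S,8aS)-octahydronaphthalene, an ent-labdane with C19, C20 and the C9 chain on one face and H5, the C6 hydroxyl and C18 on the other.

**Step 1**
Reactants: 1 propanal; 2 pent-1-en-3-one
Product: 4 (S)-2,4-dimethylcyclohex-2-en-1-one, via (S)-2-methyl-5-oxoheptanal 3 (not isolated)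
Conditions: (R)-α,α-diphenylprolinol trimethylsilyl ether (5 mol %), ethyl 3,4-dihydroxybenzoate (20 mol %), neat, 4 °C; then LiOH, iPrOH, rt
Reagents that add atoms: none
Why: Enamine-catalysed Michael addition sets the methyl-bearing centre (later C8), the enone approaching the (E)-enamine face remote from the diarylmethyl group so that the (R)-catalyst should give the (S)-aldehyde, and the ethyl-ketone methylene then closes the ring by intramolecular aldol condensation (Robinson-type annulation) without touching that centre.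

**Step 2**
Reactants: 4 (S)-2,4-dimethylcyclohex-2-en-1-one; 5 2-(2-bromoethyl)-2-methyl-1,3-dioxolane; 6 acrolein
Product: 9 (2R,3R,4S)-2-[(1R)-1-hydroxyprop-2-en-1-yl]-2,4-dimethyl-3-[2-(2-methyl-1,3-dioxolan-2-yl)ethyl]cyclohexan-1-one, via Grignard reagent 7 (not isolated), via bromomagnesium enolate 8 (not isolated)
Conditions: 5, Mg, THF, 25 °C; CuBr·SMe2 (10 mol %), 4, THF, −40 °C; then 6, −78 °C; aq. NH4Cl
Reagents that add atoms: none
Why: Copper-catalysed conjugate addition of the Grignard reagent should occur anti to the C8 methyl group (setting C9), acrolein then attacks the tetrasubstituted enolate anti to the new C9 chain (setting C10), and a closed chair-like Zimmerman–Traxler aldol transition state with the vinyl group equatorial places the C1 oxygen syn to the C10 methyl group (tandem conjugate addition–aldol reaction).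

**Step 3**
Reactants: 9 aldol adduct; 10 2-(diethoxyphosphoryl)propanoic acid
Product: 11 (1R)-1-[(1R,2R,3S)-1,3-dimethyl-2-[2-(2-methyl-1,3-dioxolan-2-yl)ethyl]-6-oxocyclohexyl]prop-2-en-1-yl 2-(diethoxyphosphoryl)propanoate (epimers at the phosphonate carbon)
Conditions: DCC, DMAP (cat.), CH2Cl2, 0 °C → rt
Reagents that add atoms: none
Why: Steglich esterification acylates the hindered allylic alcohol under neutral conditions that avoid retro-aldol cleavage, and the only new centre (the phosphonate carbon) is erased in step 4.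

**Step 4**
Reactants: 11 phosphonate ester
Product: 12 (1R,7S,8R,8aS)-1-ethenyl-4,7,8a-trimethyl-8-[2-(2-methyl-1,3-dioxolan-2-yl)ethyl]-1,5,6,7,8,8a-hexahydro-3H-isochromen-3-one
Conditions: NaH, THF, 0 → 65 °C
Reagents that add atoms: none
Why: Intramolecular Horner–Wadsworth–Emmons olefination of the ring ketone by the tethered phosphonate anion closes the six-membered unsaturated lactone, the ring fixing the geometry of the new C4=C5 bond, and no stereocentre is formed.

**Step 5**
Reactants: 12 unsaturated vinyl lactone
Product: 15 methyl (1S,4aS,5R,6S)-1,4a,6-trimethyl-5-[2-(2-methyl-1,3-dioxolan-2-yl)ethyl]-1,2,4a,5,6,7-hexahydronaphthalene-1-carboxylate, via silyl ketene acetal 13 (not isolated), via silyl ester 14 (not isolated)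
Conditions: LiN(iPr)2, TBSCl, HMPA, THF, −78 °C → rt; PhMe, 110 °C; then Bu4NF, MeI, THF, rt
Reagents that add atoms: iodomethane, CI
Why: Kinetic γ-deprotonation at C6 and O-silylation give the cyclic silyl ketene acetal 13, in which C5 is sp2 so that the lactone can fold into the boat-like, bicyclo[2.2.2]-type transition state that a lactone-bridged [3,3]-sigmatropic shift requires; on heating the O–C1 bond breaks while C3 bonds to C4 (Ireland–Claisen rearrangement, the closest known type being the ring contraction of vinyl lactone silyl ketene acetals to cycloalkenecarboxylic acids). Ring A, a cyclohexene with a cis C1=C2 bond, is closed by this pericyclic ring contraction of the six-membered lactone, the allyl unit C1–C2–C3 being transposed suprafacially. The quaternary centre C4 is controlled by C1 alone: C3 can only reach the face of C4 on which the vinyl group sits, the face cis to the C10 methyl group, so the C4 methyl should end up cis to the C10 methyl and C18 trans to it. The step needs site selectivity for the α-carbon C4 of the dienolate, which the [3,3] geometry secures because C6 cannot be reached, and O- over C-silylation, which TBSCl with HMPA secures. Fluoride then cleaves the silyl ester 14 and the carboxylate is methylated in the same flask; the C5=C6 alkene left by the deconjugative rearrangement is kept for step 9.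

**Step 6**
Reactants: 15 diene ester
Product: 16 methyl (1S,4aS,5R,6S)-1,4a,6-trimethyl-5-[2-(2-methyl-1,3-dioxolan-2-yl)ethyl]-1,2,3,4,4a,5,6,7-octahydronaphthalene-1-carboxylate
Conditions: H2 (1 atm), RhCl(PPh3)3 (5 mol %), PhH/EtOH, rt
Reagents that add atoms: none
Why: Homogeneous hydrogenation should reduce the cis-disubstituted C1=C2 alkene and leave the trisubstituted C5=C6 alkene, which is flanked by two quaternary carbons, untouched; no stereocentre is formed.

**Step 7**
Reactants: 16 Δ5 ester
Product: 18 methyl (1S,4aS,5R)-1,4a,6-trimethyl-5-[2-(2-methyl-1,3-dioxolan-2-yl)ethyl]-1,2,3,4,4a,5-hexahydronaphthalene-1-carboxylate, via allylic bromide 17 (not isolated)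
Conditions: NBS, AIBN (cat.), NaHCO3, cyclohexane, 80 °C; then Bu4NF, THF, 0 °C → rt
Reagents that add atoms: none
Why: Wohl–Ziegler bromination can only occur at C7 because the other allylic carbons (C4, C10) are quaternary, and fluoride-induced dehydrobromination toward C8–H gives the homoannular 5,7-diene, which erases the C8 stereocentre whose relay task ended in step 2.

**Step 8**
Reactants: 18 5,7-diene ester
Product: 19 [(1S,4aS,5R)-1,4a,6-trimethyl-5-[2-(2-methyl-1,3-dioxolan-2-yl)ethyl]-1,2,3,4,4a,5-hexahydronaphthalen-1-yl]methanol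
Conditions: LiAlH4, THF, 0 °C → rt
Reagents that add atoms: none
Why: Hydride reduction of the neopentyl methyl ester gives the primary alcohol (C18) and leaves the diene and the ketal intact; no stereocentre is affected.

**Step 9**
Reactants: 19 dienol
Product: 21 (1R,4R,4aS,8S,8aS)-8-(hydroxymethyl)-3,4a,8-trimethyl-4-[2-(2-methyl-1,3-dioxolan-2-yl)ethyl]-1,4,4a,5,6,7,8,8a-octahydronaphthalen-1-ol, via C6 alkylborane 20 (not isolated)
Conditions: BH3·THF (3 equiv), THF, 0 °C → rt; then NaOH, H2O2, 0 °C → rt
Reagents that add atoms: hydrogen peroxide, OO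
Why: Hydroboration–oxidation of the 5,7-diene, as known for steroidal 5,7-dienes, should place boron on C6 and hydrogen on C5 by syn addition from the face opposite the axial C10 and C4 methyl groups, setting the trans ring fusion (C5) and the equatorial C6 hydroxyl in one event while keeping the C7=C8 alkene.

**Step 10**
Reactants: 21 diol ketal
Product: 22 4-[(1R,4R,4aS,5S,8aS)-4-hydroxy-5-(hydroxymethyl)-2,5,8a-trimethyl-1,4,4a,5,6,7,8,8a-octahydronaphthalen-1-yl]butan-2-one
Conditions: PPTS, acetone/H2O, 50 °C
Reagents that add atoms: water, O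
Why: Mild acid-catalysed ketal hydrolysis should release the methyl ketone without ionising the allylic alcohol; no stereocentre is affected.

**Step 11**
Reactants: 22 keto diol; 23 trimethyl phosphonoacetate
Product: 24 methyl (2E)-5-[(1R,4R,4aS,5S,8aS)-4-hydroxy-5-(hydroxymethyl)-2,5,8a-trimethyl-1,4,4a,5,6,7,8,8a-octahydronaphthalen-1-yl]-3-methylpent-2-enoate (CNP0149445.1)
Conditions: 23 (excess), NaH, THF, 0 → 65 °C
Reagents that add atoms: none
Why: Horner–Wadsworth–Emmons olefination of the methyl ketone with an excess of the phosphonate anion (the two hydroxyl groups being carried as alkoxides) should give the trisubstituted enoate with the E isomer favoured under thermodynamic control, the minor Z isomer to be removed by chromatography.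

**Compound list**

1 | propanal | CCC=O | starting material
2 | pent-1-en-3-one | CCC(=O)C=C | starting material
3 | (S)-2-methyl-5-oxoheptanal | CCC(=O)CC[C@H](C)C=O | intermediate
4 | (S)-2,4-dimethylcyclohex-2-en-1-one | O=C1CC[C@H](C)C=C1C | intermediate
5 | 2-(2-bromoethyl)-2-methyl-1,3-dioxolane | CC1(CCBr)OCCO1 | starting material
6 | acrolein (prop-2-enal) | C=CC=O | starting material
7 | [2-(2-methyl-1,3-dioxolan-2-yl)ethyl]magnesium bromide | CC1(CC[Mg]Br)OCCO1 | intermediate
8 | bromomagnesium enolate of the trans-3,4-disubstituted 2-methylcyclohexanone (C10=C5–OMgBr) | Br[Mg]OC1=C(C)[C@H](CCC2(C)OCCO2)[C@@H](C)CC1 | intermediate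
9 | (2R,3R,4S)-2-[(1R)-1-hydroxyprop-2-en-1-yl]-2,4-dimethyl-3-[2-(2-methyl-1,3-dioxolan-2-yl)ethyl]cyclohexan-1-one | C=C[C@@H](O)[C@@]1(C)[C@H](CCC2(C)OCCO2)[C@@H](C)CCC1=O | intermediate
10 | 2-(diethoxyphosphoryl)propanoic acid | CCOP(=O)(OCC)C(C)C(=O)O | starting material
11 | (1R)-1-[(1R,2R,3S)-1,3-dimethyl-2-[2-(2-methyl-1,3-dioxolan-2-yl)ethyl]-6-oxocyclohexyl]prop-2-en-1-yl 2-(diethoxyphosphoryl)propanoate | C=C[C@@H](OC(=O)C(C)P(=O)(OCC)OCC)[C@@]1(C)[C@H](CCC2(C)OCCO2)[C@@H](C)CCC1=O | intermediate
12 | (1R,7S,8R,8aS)-1-ethenyl-4,7,8a-trimethyl-8-[2-(2-methyl-1,3-dioxolan-2-yl)ethyl]-1,5,6,7,8,8a-hexahydro-3H-isochromen-3-one | C=C[C@H]1OC(=O)C(C)=C2CC[C@H](C)[C@@H](CCC3(C)OCCO3)[C@]12C | intermediate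
13 | tert-butyldimethylsilyl ketene acetal of 12 (3-silyloxy-1H-isochromene with C18=C4 and C5=C6 double bonds) | C=C[C@H]1OC(O[Si](C)(C)C(C)(C)C)=C(C)C2=CC[C@H](C)[C@@H](CCC3(C)OCCO3)[C@]12C | intermediate
14 | tert-butyldimethylsilyl ester of the rearranged acid (ring A closed, C1=C2 and C5=C6 alkenes) | CC1(CC[C@@H]2[C@@H](C)CC=C3[C@@](C)(C(=O)O[Si](C)(C)C(C)(C)C)CC=C[C@@]23C)OCCO1 | intermediate
15 | methyl (1S,4aS,5R,6S)-1,4a,6-trimethyl-5-[2-(2-methyl-1,3-dioxolan-2-yl)ethyl]-1,2,4a,5,6,7-hexahydronaphthalene-1-carboxylate | CC1(CC[C@@H]2[C@@H](C)CC=C3[C@@](C)(C(=O)OC)CC=C[C@@]23C)OCCO1 | intermediate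
16 | methyl (1S,4aS,5R,6S)-1,4a,6-trimethyl-5-[2-(2-methyl-1,3-dioxolan-2-yl)ethyl]-1,2,3,4,4a,5,6,7-octahydronaphthalene-1-carboxylate | CC1(CC[C@@H]2[C@@H](C)CC=C3[C@@](C)(C(=O)OC)CCC[C@@]23C)OCCO1 | intermediate
17 | C7 bromide of 16 (both C7 epimers) | CC1(CC[C@@H]2[C@@H](C)C(Br)C=C3[C@@](C)(C(=O)OC)CCC[C@@]23C)OCCO1 | intermediate
18 | methyl (1S,4aS,5R)-1,4a,6-trimethyl-5-[2-(2-methyl-1,3-dioxolan-2-yl)ethyl]-1,2,3,4,4a,5-hexahydronaphthalene-1-carboxylate | CC1(CC[C@@H]2C(C)=CC=C3[C@@](C)(C(=O)OC)CCC[C@@]23C)OCCO1 | intermediate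
19 | [(1S,4aS,5R)-1,4a,6-trimethyl-5-[2-(2-methyl-1,3-dioxolan-2-yl)ethyl]-1,2,3,4,4a,5-hexahydronaphthalen-1-yl]methanol | CC1(CC[C@@H]2C(C)=CC=C3[C@@](C)(CO)CCC[C@@]23C)OCCO1 | intermediate
20 | C6 alkylborane of 19 (boron on C6 cis to H5, O18 as its alkoxyborane) | CC1(CC[C@@H]2C(C)=C[C@@H]([BH2])[C@@H]3[C@@](C)(CO[BH2])CCC[C@@]23C)OCCO1 | intermediate
21 | (1R,4R,4aS,8S,8aS)-8-(hydroxymethyl)-3,4a,8-trimethyl-4-[2-(2-methyl-1,3-dioxolan-2-yl)ethyl]-1,4,4a,5,6,7,8,8a-octahydronaphthalen-1-ol | CC1(CC[C@@H]2C(C)=C[C@@H](O)[C@@H]3[C@@](C)(CO)CCC[C@@]23C)OCCO1 | intermediate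
22 | 4-[(1R,4R,4aS,5S,8aS)-4-hydroxy-5-(hydroxymethyl)-2,5,8a-trimethyl-1,4,4a,5,6,7,8,8a-octahydronaphthalen-1-yl]butan-2-one | CC(=O)CC[C@@H]1C(C)=C[C@@H](O)[C@@H]2[C@@](C)(CO)CCC[C@@]12C | intermediate
23 | trimethyl phosphonoacetate | COC(=O)CP(=O)(OC)OC | starting material
24 | methyl (2E)-5-[(1R,4R,4aS,5S,8aS)-4-hydroxy-5-(hydroxymethyl)-2,5,8a-trimethyl-1,4,4a,5,6,7,8,8a-octahydronaphthalen-1-yl]-3-methylpent-2-enoate | COC(=O)/C=C(\C)CC[C@@H]1C(C)=C[C@@H](O)[C@@H]2[C@@](C)(CO)CCC[C@@]12C | target

**Totals**

Total step count: 11. Longest linear sequence: 11 steps (1 and 2 to 24).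

**Steps most likely to fail**

1. Step 5 (key step). The conjugated silyl ketene acetal may not reach the strained boat transition state, because the diene must twist out of conjugation and the C10 substituents crowd the vinyl bridge. Desilylation, C-silylation or thermal decomposition could then outrun the rearrangement.
 Fallback (ring A is still closed through the C3–C4 bond, by dienolate alkylation instead of a sigmatropic shift; it sets out from 4 and comes back at 16, so step 6 is not needed):
 - Enone 4 is treated with Grignard reagent 7 and CuBr·SMe2 as in step 2, but enolate 8 is trapped with allyl iodide and HMPA to give the 2-allyl ketone F1.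
 - Addition of the lithium enolate of methyl propanoate (LiN(iPr)2, THF, −78 °C) gives the β-hydroxy ester F2.
 - SOCl2 in pyridine dehydrates it to the β,γ-unsaturated ester F3 (C5=C6).
 - 9-BBN followed by NaBO3 hydroborates only the terminal alkene and gives the primary alcohol F4.
 - I2, PPh3 and imidazole convert it into the primary iodide F5.
 - KN(SiMe3)2 in THF forms the ester dienolate, which should close ring A by 6-exo-tet alkylation at C4 and give 16.
 - In this variant the C4 configuration rests on the rotamer preference of the dienolate, not on a stereospecific transfer, and would have to be verified.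

2. Step 2. Facial control by the C8 methyl group in the conjugate addition may be incomplete. The closed aldol transition state of a tetrasubstituted enolate with a small aldehyde may discriminate poorly at C1, and the aldolate may revert by retro-aldol cleavage on warming.
 Fallback for the carbinol centre (reagent control instead of aldol diastereoselection; it sets out from 9 obtained as a mixture of C1 epimers and comes back at 9):
 - Dess–Martin periodinane in CH2Cl2 oxidises the mixture to the 2-acryloyl ketone F6.
 - (S)-2-methyl-CBS-oxazaborolidine with catecholborane in toluene at −78 °C should reduce the less hindered enone carbonyl, with the quaternary C10 as the large and the vinyl group as the small substituent, to the (1R)-carbinol 9.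

3. Step 7. Radical bromination may be unselective (tertiary C–H bonds, ketal), bromine may add ionically to the alkene, HBr may cleave the ketal, and elimination of the C7 bromide may be incomplete.
 Fallback (oxidation-level route to the diene; it sets out from 16 and comes back at 18):
 - CrO3·3,5-dimethylpyrazole in CH2Cl2 at −20 °C oxidises the allylic C7 methylene to the 5-en-7-one F7.
 - Tosylhydrazide in MeOH gives the tosylhydrazone F8.
 - LiH in toluene at 110 °C (Bamford–Stevens reaction, as used for steroidal 5,7-dienes) should give diene 18.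

**Further compounds**

F1 | step 5 | (2S,3R,4S)-2,4-dimethyl-3-[2-(2-methyl-1,3-dioxolan-2-yl)ethyl]-2-(prop-2-en-1-yl)cyclohexan-1-one | C=CC[C@@]1(C)[C@H](CCC2(C)OCCO2)[C@@H](C)CCC1=O
F2 | step 5 | methyl 2-(1-hydroxycyclohexyl)propanoate adduct of F1 (tertiary alcohol at C5, epimers at C4 and C5) | COC(=O)C(C)C1(O)CC[C@H](C)[C@@H](CCC2(C)OCCO2)[C@]1(C)CC=C
F3 | step 5 | β,γ-unsaturated ester from F2 (C5=C6 alkene, epimers at C4) | COC(=O)C(C)C1=CC[C@H](C)[C@@H](CCC2(C)OCCO2)[C@]1(C)CC=C
F4 | step 5 | primary alcohol from F3 (3-hydroxypropyl group on C10) | COC(=O)C(C)C1=CC[C@H](C)[C@@H](CCC2(C)OCCO2)[C@]1(C)CCCO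
F5 | step 5 | primary iodide from F4 (3-iodopropyl group on C10) | COC(=O)C(C)C1=CC[C@H](C)[C@@H](CCC2(C)OCCO2)[C@]1(C)CCCI
F6 | step 2 | 2-acryloyl ketone from 9 (C1 ketone, configuration at C8, C9 and C10 as in 9) | C=CC(=O)[C@@]1(C)[C@H](CCC2(C)OCCO2)[C@@H](C)CCC1=O
F7 | step 7 | 5-en-7-one from 16 (ketone at C7) | CC1(CC[C@@H]2[C@@H](C)C(=O)C=C3[C@@](C)(C(=O)OC)CCC[C@@]23C)OCCO1
F8 | step 7 | p-toluenesulfonylhydrazone of F7 | CC1(CC[C@@H]2[C@@H](C)C(=NNS(=O)(=O)c4ccc(C)cc4)C=C3[C@@](C)(C(=O)OC)CCC[C@@]23C)OCCO1
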